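**Plan**

- Late cuts: the 4'-O–prenyl bond, then C3=C4 back to a chroman, the C7 and 4' hydroxyls back to isopropyl and benzyl ethers, the C6 1,2-dione back to a diarylalkyne, and C5–OMe back to C5–OH.
- Core cut: ring A is opened at C8–C8a and C4a–C5. This is possible because C5(–O), C6(–C), C7(–O) and C8(–H) are contiguous and map onto C1(=O), C2, C3(–OiPr) and C4(–Cl) of a squarate-derived cyclobutenone, while C8a(–O1)=C4a is the enol ether double bond of a 2,2-dimethyl-3,4-dihydro-2H-pyran carrying tin on the oxygen-bearing carbon.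
- Forward order: the pyran ring is made first (steps 1–4), the 4-oxyphenyl ring enters with the alkyne on the four-membered ring (steps 5–8), ring A is built onto the pyran in step 9, and steps 10–14 adjust oxidation level and protecting groups.
- Stereochemistry: the target has no stereocentre. The lactol carbon, C4 of the cyclobutenones and C4a of the dienone are racemic and disappear; the one geometric demand (the ketene geometry) is met by reversible ring opening.

Key step: step 9

Assumption: every chiral intermediate (lactol, cyclobutenones, dienone) is used as the racemate, since none of these centres reaches the achiral target.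

**Step 1**
Reactants: 1 5-oxohexanoic acid
Product: 3 6,6-dimethyltetrahydro-2H-pyran-2-one, via 5-hydroxy-5-methylhexanoic acid 2 (not isolated)
Conditions: MeMgBr (2.2 equiv), THF, −20 °C → rt; then 2 M HCl, rt
Reagents that add atoms: methylmagnesium bromide, C[Mg]Br
Why: Grignard addition, in which the first equivalent only forms the unreactive carboxylate, the second adds to the ketone, and the tertiary δ-hydroxy acid 2 should lactonise on acidification (gem-dimethyl effect).

**Step 2**
Reactants: 3 6,6-dimethyltetrahydro-2H-pyran-2-one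
Product: 4 racemic 6,6-dimethyltetrahydro-2H-pyran-2-ol
Conditions: iBu2AlH (1.1 equiv), CH2Cl2, −78 °C; aq. potassium sodium tartrate
Reagents that add atoms: none
Why: Partial reduction of a lactone to the lactol, since the tetrahedral aluminium hemiacetal is stable at −78 °C; the new hemiacetal centre is uncontrolled and is removed in step 3.

**Step 3**
Reactants: 4 racemic 6,6-dimethyltetrahydro-2H-pyran-2-ol
Product: 6 2,2-dimethyl-3,4-dihydro-2H-pyran, via anomeric mesylate 5 (not isolated)
Conditions: MsCl, Et3N, CH2Cl2, 0 °C → 40 °C; distillation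
Reagents that add atoms: none
Why: Lactol dehydration, in which sulfonylation of the hemiacetal hydroxyl gives the labile mesylate 5 and Et3N-assisted β-elimination through the oxocarbenium ion should give the cyclic enol ether.

**Step 4**
Reactants: 6 2,2-dimethyl-3,4-dihydro-2H-pyran
Product: 8 tributyl(6,6-dimethyl-5,6-dihydro-4H-pyran-2-yl)stannane, via lithiated enol ether 7 (not isolated)
Conditions: t-BuLi, THF, −78 → 0 °C; Bu3SnCl, −78 °C → rt
Reagents that add atoms: tributyltin chloride, CCCC[Sn](Cl)(CCCC)CCCC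
Why: α-Lithiation of a cyclic enol ether (the vinylic C–H next to oxygen is the most acidic site) followed by electrophilic stannylation.

**Step 5**
Reactants: 9 4-(benzyloxy)benzaldehyde
Product: 10 1-(benzyloxy)-4-ethynylbenzene
Conditions: dimethyl (1-diazo-2-oxopropyl)phosphonate, K2CO3, MeOH, rt
Reagents that add atoms: dimethyl (1-diazo-2-oxopropyl)phosphonate, CC(=O)C(=[N+]=[N-])P(=O)(OC)OC
Why: Seyferth–Gilbert homologation in the Ohira–Bestmann version, which converts a non-enolisable aryl aldehyde into the terminal alkyne under conditions that leave the benzyl ether untouched.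

**Step 6**
Reactants: 10 1-(benzyloxy)-4-ethynylbenzene; 11 diisopropyl squarate (3,4-di(propan-2-yloxy)cyclobut-3-ene-1,2-dione)
Product: 14 3-{[4-(benzyloxy)phenyl]ethynyl}-4-(propan-2-yloxy)cyclobut-3-ene-1,2-dione, via lithium acetylide 12 (not isolated), via carbinol adduct 13 (not isolated)
Conditions: n-BuLi, THF, −78 °C; 11, −78 °C; 1 M HCl quench; then conc. HCl (cat.), CH2Cl2, rt
Reagents that add atoms: water (from the aqueous HCl; its oxygen becomes the new carbonyl oxygen), O
Why: 1,2-Addition of a lithium acetylide to one squarate carbonyl, then acid-catalysed allylic transposition of carbinol 13 (ionisation to an alkoxy-stabilised cyclobutenyl cation, capture by water at the alkoxy carbon, loss of propan-2-ol) should give the alkynyl cyclobutenedione; the racemic carbinol centre of 13 disappears.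

**Step 7**
Reactants: 14 3-{[4-(benzyloxy)phenyl]ethynyl}-4-(propan-2-yloxy)cyclobut-3-ene-1,2-dione
Product: 15 racemic 2-{[4-(benzyloxy)phenyl]ethynyl}-4-hydroxy-3-(propan-2-yloxy)cyclobut-2-en-1-one
Conditions: LiAlH(OtBu)3, THF, −78 °C
Reagents that add atoms: none
Why: Chemoselective 1,2-reduction by a bulky hydride, because the carbonyl next to the isopropoxy carbon is a cross-conjugated ketone and far more electrophilic than the vinylogous ester carbonyl next to the alkynyl carbon; the new secondary carbinol is racemic and needs no control.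

**Step 8**
Reactants: 15 racemic 2-{[4-(benzyloxy)phenyl]ethynyl}-4-hydroxy-3-(propan-2-yloxy)cyclobut-2-en-1-one
Product: 17 racemic 2-{[4-(benzyloxy)phenyl]ethynyl}-4-chloro-3-(propan-2-yloxy)cyclobut-2-en-1-one, via mesylate 16 (not isolated)
Conditions: MsCl, LiCl, 2,4,6-collidine, DMF, 0 °C
Reagents that add atoms: lithium chloride, [Li+].[Cl-]
Why: Alcohol-to-chloride exchange through the mesylate, in which the allylic, α-keto mesylate 16 is displaced in situ by chloride (SN2) under non-acidic conditions and the alkoxy group on the central carbon of the would-be allyl cation gives ionisation no help; the C4 configuration is irrelevant because the centre is lost in step 9.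

**Step 9**
Reactants: 17 racemic 2-{[4-(benzyloxy)phenyl]ethynyl}-4-chloro-3-(propan-2-yloxy)cyclobut-2-en-1-one; 8 tributyl(6,6-dimethyl-5,6-dihydro-4H-pyran-2-yl)stannane
Product: 21 6-{[4-(benzyloxy)phenyl]ethynyl}-2,2-dimethyl-7-(propan-2-yloxy)chroman-5-ol, via cyclobutenone 18 (not isolated), via dienylketene 19 (not isolated), via dienone 20 (not isolated)
Conditions: Pd2(dba)3 (2.5 mol %), tri(2-furyl)phosphine (10 mol %), 1,4-dioxane, 50 °C, then 100 °C
Reagents that add atoms: none
Why: Zerovalent palladium inserts into the allylic C4–Cl bond of 17, the α-alkoxyvinyl group passes from tin to palladium (Stille coupling) and reductive elimination at the unsubstituted allyl terminus forms the C8–C8a bond in cyclobutenone 18. On heating, 18 opens reversibly by conrotatory 4π electrocyclic ring opening to dienylketene 19, whose ketene carbon (future C5) and enol ether β-carbon (future C4a) are joined by a disrotatory 6π electrocyclisation that closes ring A as dienone 20, and enolisation gives phenol 21. The closest known reaction type is the palladium-catalysed coupling of 4-chlorocyclobutenones with alkenylstannanes that delivers phenols in one pot, a relative of the Moore rearrangement and the Danheiser benzannulation. No lasting stereocentre is formed, since C4 of 18 and C4a of 20 become aromatic carbons. Coupling at C4 and not C2 is secured by the fully substituted, alkynyl-bearing C2 terminus and by retention of the vinylogous ester conjugation, and only the ketene isomer with the pyranyl group turned inward can cyclise while the other reverts to 18, so the pattern C5–OH, C6–alkynyl, C7–OiPr, C8–H follows directly from C1 to C4 of 17. A phosphine-ligated zerovalent catalyst, a neutral medium and a short time at 100 °C are chosen so that the free C5 hydroxyl does not add to the neighbouring alkyne.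

**Step 10**
Reactants: 21 6-{[4-(benzyloxy)phenyl]ethynyl}-2,2-dimethyl-7-(propan-2-yloxy)chroman-5-ol
Product: 22 6-{[4-(benzyloxy)phenyl]ethynyl}-5-methoxy-2,2-dimethyl-7-(propan-2-yloxy)chromane
Conditions: MeI, K2CO3, acetone, 40 °C
Reagents that add atoms: iodomethane, CI
Why: Williamson O-methylation of the only free phenol under mild carbonate conditions, which also removes the nucleophile that could attack the alkyne.

**Step 11**
Reactants: 22 6-{[4-(benzyloxy)phenyl]ethynyl}-5-methoxy-2,2-dimethyl-7-(propan-2-yloxy)chromane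
Product: 23 1-[4-(benzyloxy)phenyl]-2-[5-methoxy-2,2-dimethyl-7-(propan-2-yloxy)chroman-6-yl]ethane-1,2-dione
Conditions: KMnO4, NaHCO3, MgSO4, acetone/H2O, 0 °C → rt
Reagents that add atoms: potassium permanganate, [K+].[O-][Mn](=O)(=O)=O
Why: Permanganate oxidation of a diarylalkyne to a benzil through the cyclic manganate ester, with NaHCO3/MgSO4 buffering to suppress C–C cleavage, while the aryl ethers and the saturated chroman should be inert at room temperature.

**Step 12**
Reactants: 23 1-[4-(benzyloxy)phenyl]-2-[5-methoxy-2,2-dimethyl-7-(propan-2-yloxy)chroman-6-yl]ethane-1,2-dione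
Product: 24 1-(7-hydroxy-5-methoxy-2,2-dimethylchroman-6-yl)-2-(4-hydroxyphenyl)ethane-1,2-dione
Conditions: BCl3, pentamethylbenzene, CH2Cl2, −78 → −20 °C; H2O quench
Reagents that add atoms: none
Why: Lewis-acid ether cleavage, in which BCl3 chelated between the C6 carbonyl and O7 removes the secondary isopropyl group at low temperature where the C5 methyl ether survives, and the 4'-benzyl ether is cleaved in the same pot with pentamethylbenzene trapping the benzyl cation (Friedel–Crafts capture).

**Step 13**
Reactants: 24 1-(7-hydroxy-5-methoxy-2,2-dimethylchroman-6-yl)-2-(4-hydroxyphenyl)ethane-1,2-dione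
Product: 25 1-(7-hydroxy-5-methoxy-2,2-dimethyl-2H-chromen-6-yl)-2-(4-hydroxyphenyl)ethane-1,2-dione
Conditions: DDQ, 1,4-dioxane, reflux
Reagents that add atoms: none
Why: Quinone dehydrogenation of a chroman, in which DDQ abstracts hydride from benzylic C4 (cation stabilised by O1, the C5 methoxy and the para C7 hydroxyl) and loss of a C3 proton gives the 2H-chromene, the electron-poor 4'-phenol and the dione being inert.

**Step 14**
Reactants: 25 1-(7-hydroxy-5-methoxy-2,2-dimethyl-2H-chromen-6-yl)-2-(4-hydroxyphenyl)ethane-1,2-dione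
Product: 26 ficucaricone C
Conditions: prenyl bromide (1.05 equiv), K2CO3 (1.1 equiv), acetone, rt
Reagents that add atoms: 1-bromo-3-methylbut-2-ene (prenyl bromide), CC(C)=CCBr
Why: Williamson etherification, in which the unchelated, more acidic 4'-OH (para to the dione) is alkylated by SN2 on prenyl bromide while the C7–OH is held in a hydrogen bond to the C6 carbonyl.

**Compound list**

1 | 5-oxohexanoic acid | CC(=O)CCCC(=O)O | starting material
2 | 5-hydroxy-5-methylhexanoic acid | CC(C)(O)CCCC(=O)O | intermediate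
3 | 6,6-dimethyltetrahydro-2H-pyran-2-one | CC1(C)CCCC(=O)O1 | intermediate
4 | racemic 6,6-dimethyltetrahydro-2H-pyran-2-ol | CC1(C)CCCC(O)O1 | intermediate
5 | racemic 6,6-dimethyltetrahydro-2H-pyran-2-yl methanesulfonate | CC1(C)CCCC(OS(C)(=O)=O)O1 | intermediate
6 | 2,2-dimethyl-3,4-dihydro-2H-pyran | CC1(C)CCC=CO1 | intermediate
7 | (6,6-dimethyl-5,6-dihydro-4H-pyran-2-yl)lithium | [Li]C1=CCCC(C)(C)O1 | intermediate
8 | tributyl(6,6-dimethyl-5,6-dihydro-4H-pyran-2-yl)stannane | CCCC[Sn](CCCC)(CCCC)C1=CCCC(C)(C)O1 | intermediate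
9 | 4-(benzyloxy)benzaldehyde | O=Cc1ccc(OCc2ccccc2)cc1 | starting material
10 | 1-(benzyloxy)-4-ethynylbenzene | C#Cc1ccc(OCc2ccccc2)cc1 | intermediate
11 | diisopropyl squarate (3,4-di(propan-2-yloxy)cyclobut-3-ene-1,2-dione) | CC(C)OC1=C(OC(C)C)C(=O)C1=O | starting material
12 | lithium [4-(benzyloxy)phenyl]acetylide | [Li]C#Cc1ccc(OCc2ccccc2)cc1 | intermediate
13 | racemic 4-{[4-(benzyloxy)phenyl]ethynyl}-4-hydroxy-2,3-di(propan-2-yloxy)cyclobut-2-en-1-one | CC(C)OC1=C(OC(C)C)C(O)(C#Cc2ccc(OCc3ccccc3)cc2)C1=O | intermediate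
14 | 3-{[4-(benzyloxy)phenyl]ethynyl}-4-(propan-2-yloxy)cyclobut-3-ene-1,2-dione | CC(C)OC1=C(C#Cc2ccc(OCc3ccccc3)cc2)C(=O)C1=O | intermediate
15 | racemic 2-{[4-(benzyloxy)phenyl]ethynyl}-4-hydroxy-3-(propan-2-yloxy)cyclobut-2-en-1-one | CC(C)OC1=C(C#Cc2ccc(OCc3ccccc3)cc2)C(=O)C1O | intermediate
16 | racemic 3-{[4-(benzyloxy)phenyl]ethynyl}-4-oxo-2-(propan-2-yloxy)cyclobut-2-en-1-yl methanesulfonate | CC(C)OC1=C(C#Cc2ccc(OCc3ccccc3)cc2)C(=O)C1OS(C)(=O)=O | intermediate
17 | racemic 2-{[4-(benzyloxy)phenyl]ethynyl}-4-chloro-3-(propan-2-yloxy)cyclobut-2-en-1-one | CC(C)OC1=C(C#Cc2ccc(OCc3ccccc3)cc2)C(=O)C1Cl | intermediate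
18 | racemic 2-{[4-(benzyloxy)phenyl]ethynyl}-4-(6,6-dimethyl-5,6-dihydro-4H-pyran-2-yl)-3-(propan-2-yloxy)cyclobut-2-en-1-one | CC(C)OC1=C(C#Cc2ccc(OCc3ccccc3)cc2)C(=O)C1C4=CCCC(C)(C)O4 | intermediate
19 | (3E)-2-{[4-(benzyloxy)phenyl]ethynyl}-4-(6,6-dimethyl-5,6-dihydro-4H-pyran-2-yl)-3-(propan-2-yloxy)buta-1,3-dien-1-one (pyranyl group cis to the ketene arm) | O=C=C(C#Cc1ccc(OCc2ccccc2)cc1)/C(OC(C)C)=C\C1=CCCC(C)(C)O1 | intermediate
20 | racemic 6-{[4-(benzyloxy)phenyl]ethynyl}-2,2-dimethyl-7-(propan-2-yloxy)-2,3,4,4a-tetrahydro-5H-chromen-5-one (keto tautomer of 21) | CC(C)OC1=C(C#Cc2ccc(OCc3ccccc3)cc2)C(=O)C2CCC(C)(C)OC2=C1 | intermediate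
21 | 6-{[4-(benzyloxy)phenyl]ethynyl}-2,2-dimethyl-7-(propan-2-yloxy)chroman-5-ol | CC(C)Oc1cc2OC(C)(C)CCc2c(O)c1C#Cc1ccc(OCc2ccccc2)cc1 | intermediate
22 | 6-{[4-(benzyloxy)phenyl]ethynyl}-5-methoxy-2,2-dimethyl-7-(propan-2-yloxy)chromane | COc1c(C#Cc2ccc(OCc3ccccc3)cc2)c(OC(C)C)cc2c1CCC(C)(C)O2 | intermediate
23 | 1-[4-(benzyloxy)phenyl]-2-[5-methoxy-2,2-dimethyl-7-(propan-2-yloxy)chroman-6-yl]ethane-1,2-dione | COc1c(C(=O)C(=O)c2ccc(OCc3ccccc3)cc2)c(OC(C)C)cc2c1CCC(C)(C)O2 | intermediate
24 | 1-(7-hydroxy-5-methoxy-2,2-dimethylchroman-6-yl)-2-(4-hydroxyphenyl)ethane-1,2-dione | COc1c(C(=O)C(=O)c2ccc(O)cc2)c(O)cc2c1CCC(C)(C)O2 | intermediate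
25 | 1-(7-hydroxy-5-methoxy-2,2-dimethyl-2H-chromen-6-yl)-2-(4-hydroxyphenyl)ethane-1,2-dione | COc1c(C(=O)C(=O)c2ccc(O)cc2)c(O)cc2c1C=CC(C)(C)O2 | intermediate
26 | ficucaricone C, 1-(7-hydroxy-5-methoxy-2,2-dimethyl-2H-chromen-6-yl)-2-{4-[(3-methylbut-2-en-1-yl)oxy]phenyl}ethane-1,2-dione | COc1c2c(cc(O)c1C(=O)C(=O)c1ccc(OCC=C(C)C)cc1)OC(C)(C)C=C2 | target

**Step count and risks**

Total step count: 14.
Longest linear sequence: 10 steps (steps 5–14 from 4-(benzyloxy)benzaldehyde; the stannane branch, steps 1–4 followed by 9–14, is equally long).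

Steps most likely to fail:

Step 8. The activated C4–O bond may be displaced with allylic shift (chloride entering at C2), or the strained α-chloroketone may decompose during isolation. Fallback: starting from 15, acetylation (Ac2O, pyridine, DMAP cat., CH2Cl2, 0 °C) would give racemic 3-{[4-(benzyloxy)phenyl]ethynyl}-4-oxo-2-(propan-2-yloxy)cyclobut-2-en-1-yl acetate F1. As an allylic acetate it would be coupled directly with stannane 8 under zerovalent palladium with LiCl (Pd2(dba)3, LiCl, DMF, 50 → 100 °C; allylic acetate–vinylstannane coupling). The sequence would pass through 18, 19 and 20 and rejoin the route at phenol 21, so the chloride is bypassed.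

Step 9. Protodestannylation of the acid-labile α-alkoxyvinylstannane or slow tin-to-palladium transfer may let the oxocyclobutenylpalladium chloride decay, and during the hot phase palladium may promote addition of the new C5 hydroxyl to the alkyne. Fallback: starting from the lithiated enol ether 7 of step 4, transmetalation with ZnCl2 (THF, −78 → 0 °C) would give chloro(6,6-dimethyl-5,6-dihydro-4H-pyran-2-yl)zinc F2. Negishi coupling with chloride 17 (Pd(PPh3)4, THF, 20 °C) would stop at cyclobutenone 18, which would be isolated and filtered free of palladium. Heating 18 in toluene at 100 °C would then give 21 through 19 and 20, where the route is rejoined; bond formation and ring expansion are thus separated and the hot step is metal-free.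

Step 11. Over-oxidation may cleave the first-formed dione into two carboxylic acids, and permanganate may attack the benzylic C4–H bonds or the benzyl ether. Fallback: starting from 22, semihydrogenation (H2, Pd/CaCO3 poisoned with Pb(OAc)2, quinoline, EtOAc, rt) would give 6-{(Z)-2-[4-(benzyloxy)phenyl]ethenyl}-5-methoxy-2,2-dimethyl-7-(propan-2-yloxy)chromane F3. Syn-dihydroxylation (OsO4 cat., N-methylmorpholine N-oxide, acetone/H2O, rt) would give racemic erythro-(1R*,2S*)-1-[4-(benzyloxy)phenyl]-2-[5-methoxy-2,2-dimethyl-7-(propan-2-yloxy)chroman-6-yl]ethane-1,2-diol F4. Double Swern oxidation ((COCl)2, DMSO, CH2Cl2, −78 °C; Et3N) would then return to dione 23.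

**Further compounds**

F1 | step 8 | racemic 3-{[4-(benzyloxy)phenyl]ethynyl}-4-oxo-2-(propan-2-yloxy)cyclobut-2-en-1-yl acetate | CC(C)OC1=C(C#Cc2ccc(OCc3ccccc3)cc2)C(=O)C1OC(C)=O
F2 | step 9 | chloro(6,6-dimethyl-5,6-dihydro-4H-pyran-2-yl)zinc | Cl[Zn]C1=CCCC(C)(C)O1
F3 | step 11 | 6-{(Z)-2-[4-(benzyloxy)phenyl]ethenyl}-5-methoxy-2,2-dimethyl-7-(propan-2-yloxy)chromane | COc1c(/C=C\c2ccc(OCc3ccccc3)cc2)c(OC(C)C)cc2c1CCC(C)(C)O2
F4 | step 11 | racemic erythro-(1R*,2S*)-1-[4-(benzyloxy)phenyl]-2-[5-methoxy-2,2-dimethyl-7-(propan-2-yloxy)chroman-6-yl]ethane-1,2-diol | COc1c([C@@H](O)[C@@H](O)c2ccc(OCc3ccccc3)cc2)c(OC(C)C)cc2c1CCC(C)(C)O2
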